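**Assumptions.**
- The target has no stereocentres, so "single enantiomer" is vacuous. The only sp3 stereocentre in the route (C-2 of diketone **11**) is destroyed on cyclisation.
- Phloroacetophenone is assumed to mono-C-prenylate at C-3. MOMCl is assumed to cap the two less hindered OH groups of the resulting prenylated phenol.

## Retrosynthetic overview
1. Cudraflavone C comes from a flavone carrying three aryl allyl ethers (5-O, 2'-O, 4'-O) by Pd(0) deallylation.
2. Ring C is formed last, by acid cyclodehydration of an α-prenyl 1,3-diketone. This sets the 3-prenyl group, and ring C can only close through the one free ortho OH.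
3. The diketone comes from a crossed Claisen condensation of an A-ring acetophenone with methyl 2,4-bis(allyloxy)benzoate, followed by C-prenylation.
4. The hindered OH next to the A-ring prenyl is capped as an allyl ether, so the pyranone oxygen can only come from the unhindered OH. That fixes the 6-prenyl versus 8-prenyl regiochemistry.

## Route

**Step 1**
Reactants: **1** 2',4',6'-trihydroxyacetophenone; **2** prenyl bromide
Product: **3** 1-[2,4,6-trihydroxy-3-(3-methylbut-2-enyl)phenyl]ethanone
Conditions: KOH (2.2 equiv), H2O, 0 °C → rt
Reagents that add atoms: prenyl bromide, CC(C)=CCBr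
Why: C-alkylation of the phloroglucinol-type phenoxide (ortho C-prenylation). The two free ring positions are equivalent, so one regioisomer forms, and 1 equiv of bromide limits diprenylation. No stereocentre.

**Step 2**
Reactants: **3**; **4** chloromethyl methyl ether (MOMCl)
Product: **5** 1-[2-hydroxy-4,6-bis(methoxymethoxy)-3-(3-methylbut-2-enyl)phenyl]ethanone
Conditions: MOMCl (2.1 equiv), K2CO3, acetone, 0 °C → rt
Reagents that add atoms: MOMCl, COCCl
Why: Williamson-type MOM ether formation. The unhindered 4'-OH and 6'-OH react. The 2'-OH, flanked by the prenyl group and chelated to the C=O, stays free. No stereocentre.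

**Step 3**
Reactants: **5**; **6** allyl bromide
Product: **7** 1-[2-(allyloxy)-4,6-bis(methoxymethoxy)-3-(3-methylbut-2-enyl)phenyl]ethanone
Conditions: allyl bromide (1.5 equiv), Cs2CO3, DMF, 60 °C
Reagents that add atoms: allyl bromide, C=CCBr
Why: Williamson etherification caps the hindered phenol with a group that survives the later acid and base steps. This blocks that oxygen from forming the pyran ring, which fixes the 6-prenyl regiochemistry. No stereocentre.

**Step 4**
Reactants: **8** methyl 2,4-dihydroxybenzoate; **6** allyl bromide
Product: **9** methyl 2,4-bis(allyloxy)benzoate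
Conditions: allyl bromide (2.5 equiv), K2CO3, acetone, reflux
Reagents that add atoms: allyl bromide, C=CCBr
Why: double Williamson etherification. Allyl groups on the B-ring stay on through the acid cyclisation, so the B-ring 2'-OH cannot compete in ring closure. They are removed with the A-ring allyl in the last step. No stereocentre.

**Step 5**
Reactants: **7**; **9**
Product: **10** 1-[2-(allyloxy)-4,6-bis(methoxymethoxy)-3-prenylphenyl]-3-[2,4-bis(allyloxy)phenyl]propane-1,3-dione
Conditions: LiHMDS (3 equiv), THF, –78 °C → 50 °C
Reagents that add atoms: none (the acyl donor is reactant **9**; MeOH is lost)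
Why: crossed Claisen condensation (acylation of the ketone lithium enolate by the non-enolisable ester). It is equivalent to the Baker–Venkataraman diketone, and the product is driven forward as its stable enolate. No stereocentre.

**Step 6**
Reactants: **10**; **2** prenyl bromide
Product: **11** 2-prenyl-1,3-diketone
Conditions: prenyl bromide (1.3 equiv), K2CO3, KI (cat.), acetone, reflux
Reagents that add atoms: prenyl bromide, CC(C)=CCBr
Why: C-alkylation of the soft, doubly activated 1,3-diketone enolate. No free phenol is present to compete. A transient sp3 stereocentre forms (racemic, enolisable) and is lost on cyclisation.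

**Step 7**
Reactants: **11**
Product: **12** 5-(allyloxy)-2-[2,4-bis(allyloxy)phenyl]-7-hydroxy-3,6-bis(3-methylbut-2-enyl)chromen-4-one
Conditions: conc. HCl, MeOH, 60 °C → reflux
Reagents that add atoms: none
Why: acid-mediated MOM cleavage and flavone cyclodehydration. The only free ortho-OH is the unhindered 6'-OH, so the pyranone oxygen lands away from the prenyl group, giving the 6-prenyl regiochemistry. Aryl allyl ethers and the prenyl alkenes are inert to dilute HCl. No stereocentre.

**Step 8**
Reactants: **12**
Product: **13** cudraflavone C
Conditions: Pd(PPh3)4 (10 mol %), K2CO3 (6 equiv), MeOH, 65 °C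
Reagents that add atoms: none (allyl is transferred to MeOH)
Why: Tsuji–Trost-type Pd(0) deallylation of three aryl allyl ethers. The C-prenyl groups are not leaving groups and stay intact. The product is achiral.

## Compound list
1 | 2',4',6'-trihydroxyacetophenone | CC(=O)c1c(O)cc(O)cc1O | starting material
2 | prenyl bromide (1-bromo-3-methylbut-2-ene) | CC(C)=CCBr | starting material
3 | 1-[2,4,6-trihydroxy-3-prenylphenyl]ethanone | CC(=O)c1c(O)cc(O)c(CC=C(C)C)c1O | intermediate
4 | chloromethyl methyl ether (MOMCl) | COCCl | starting material
5 | 1-[2-hydroxy-4,6-bis(MOMO)-3-prenylphenyl]ethanone | CC(=O)c1c(O)c(CC=C(C)C)c(OCOC)cc1OCOC | intermediate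
6 | allyl bromide | C=CCBr | starting material
7 | 1-[2-allyloxy-4,6-bis(MOMO)-3-prenylphenyl]ethanone | CC(=O)c1c(OCOC)cc(OCOC)c(CC=C(C)C)c1OCC=C | intermediate
8 | methyl 2,4-dihydroxybenzoate | COC(=O)c1ccc(O)cc1O | starting material
9 | methyl 2,4-bis(allyloxy)benzoate | COC(=O)c1ccc(OCC=C)cc1OCC=C | intermediate
10 | 1,3-diketone (A-ring aryl, B-ring aryl) | O=C(CC(=O)c1ccc(OCC=C)cc1OCC=C)c1c(OCOC)cc(OCOC)c(CC=C(C)C)c1OCC=C | intermediate
11 | 2-prenyl-1,3-diketone | O=C(C(CC=C(C)C)C(=O)c1ccc(OCC=C)cc1OCC=C)c1c(OCOC)cc(OCOC)c(CC=C(C)C)c1OCC=C | intermediate
12 | 5-allyloxy-2-[2,4-bis(allyloxy)phenyl]-7-hydroxy-3,6-diprenylchromone | CC(C)=CCc1c(OCC=C)c2c(=O)c(CC=C(C)C)c(-c3ccc(OCC=C)cc3OCC=C)oc2cc1O | intermediate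
13 | cudraflavone C (achiral) | CC(C)=CCc1c(O)cc2oc(-c3ccc(O)cc3O)c(CC=C(C)C)c(=O)c2c1O | target

## Totals
Total steps: 8. Longest linear sequence: 7 (1 → 3 → 5 → 7 → 10 → 11 → 12 → 13).

## Three steps most likely to fail
1. **Step 2 (regioselective bis-MOM protection).** If MOM also lands on the hindered 2'-OH, the wrong oxygen is left free. Fallback: change the order. Bis-MOM protect symmetric phloroacetophenone first, which needs no selectivity, then do an ortho-directed C-prenylation of the lone phenol (via its Mg phenoxide). Allylate the free OH next to the prenyl group, giving the same compound **7**.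
2. **Step 5 (Claisen condensation).** The ketone is di-ortho-substituted and the ester is electron-rich, so the yield may be poor. Fallback: change the acyl donor class. Convert the B-ring ester to the Weinreb amide or the acid chloride and acylate the preformed ketone enolate, or swap the enolate/electrophile roles so the B-ring acetophenone is the enolate partner.
3. **Step 7 (acid cyclodehydration).** A 2-alkyl diketone cyclises slowly, and the acid may trigger chroman formation from 4'-OH plus the adjacent prenyl. Fallback: remove the MOM groups under non-protic Lewis-acid conditions (MgBr2 or ZnBr2/n-PrSH). Then close the ring with a Mitsunobu-type cyclodehydration (PPh3, DIAD, THF, rt) on the hydroxy-diketone.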